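The plan rests on cutting ring B at C8–C9 and C5–C6 (guaiane numbering). The feature exploited is that C5, C1, C10 and C9 of the target, joined through the C1=C10 alkene at the ring-fusion carbon, are the imprint of a 1-isopropenylcyclopentene diene. C6–C7–C8 is then a three-carbon oxyallyl unit with oxygen on C8. One Lewis-acid (4+3) cycloaddition of 2-(triisopropylsilyloxy)acrolein closes ring B, leaves C1=C10 in place, puts a ketone on C7 and a silyl ether on C8, and sets C5 and C8. Its precursor is the (R)-silyl ether of 3-isopropenylcyclopent-2-en-1-ol, whose C4 carbinol steers the reagent and later becomes the methyl-bearing carbon.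

Key step: step 6

Convention: guaiane numbering is used for all bicyclic compounds (ring A = C1–C5, ring B = C1, C5–C10). α is the face that carries H5 and β is the opposite face.
Assumption: (E)-4-acetoxy-3-methoxycinnamic acid (O-acetylferulic acid) is taken as a purchasable starting material.

Step 1
Reactants: 1 3-ethoxycyclopent-2-en-1-one; 2 isopropenylmagnesium bromide
Product: 4 3-(prop-1-en-2-yl)cyclopent-2-en-1-one, via tertiary allylic carbinol 3 (not isolated)
Conditions: THF, 0 °C; then 1 M HCl, rt
Reagents that add atoms: water, O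
Why: Stork–Danheiser transposition: the Grignard reagent adds 1,2 to the vinylogous ester, and aqueous acid ionises carbinol 3 and hydrolyses the enol ether, which moves the carbonyl group and leaves no stereocentre.

Step 2
Reactants: 4 3-(prop-1-en-2-yl)cyclopent-2-en-1-one
Product: 5 (R)-3-(prop-1-en-2-yl)cyclopent-2-en-1-ol
Conditions: (S)-2-methyl-CBS-oxazaborolidine (15 mol %), catecholborane, toluene, −78 °C
Reagents that add atoms: none
Why: Corey–Bakshi–Shibata reduction: the (S)-oxazaborolidine places the alkenyl branch as the large group and delivers hydride to give the (R)-carbinol (future C4), while catecholborane at this temperature should leave both alkenes alone.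

Step 3
Reactants: 5 (R)-3-(prop-1-en-2-yl)cyclopent-2-en-1-ol
Product: 6 (R)-tert-butyldiphenylsilyl ether of 5
Conditions: TBDPSCl, imidazole, DMF, rt
Reagents that add atoms: tert-butyl(chloro)diphenylsilane, CC(C)(C)[Si](Cl)(c1ccccc1)c1ccccc1
Why: Imidazole-promoted O-silylation without change at C4; TBDPS is chosen because its weakly Lewis-basic oxygen resists ionisation of this doubly allylic C–O bond under Sc(OTf)3 and because its bulk screens the α-face and the surroundings of C5.

Step 4
Reactants: 7 1,1-dimethoxypropan-2-one
Product: 8 3,3-dimethoxy-2-(triisopropylsilyloxy)prop-1-ene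
Conditions: TIPSOTf, Et3N, CH2Cl2, 0 °C → rt
Reagents that add atoms: triisopropylsilyl triflate, CC(C)[Si](C(C)C)(C(C)C)OS(=O)(=O)C(F)(F)F
Why: Soft enolisation and O-silylation of a methyl ketone, which should occur on the unhindered CH3 side and not at the acetal CH.

Step 5
Reactants: 8 3,3-dimethoxy-2-(triisopropylsilyloxy)prop-1-ene
Product: 9 2-(triisopropylsilyloxy)prop-2-enal
Conditions: SiO2, 10% aq. oxalic acid, CH2Cl2, rt
Reagents that add atoms: water, O
Why: Mild acetal hydrolysis on wet acidic silica: the allylic-type acetal ionises easily, whereas the bulky TIPS enol ether should survive.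

Step 6
Reactants: 6 (R)-tert-butyldiphenylsilyl ether of 3-(prop-1-en-2-yl)cyclopent-2-en-1-ol; 9 2-(triisopropylsilyloxy)prop-2-enal
Product: 10 (4R,5R,8S)-4α-(tert-butyldiphenylsilyloxy)-8α-(triisopropylsilyloxy)-11,12,13,15-tetranorguai-1(10)-en-7-one (H5 α)
Conditions: Sc(OTf)3 (10 mol %), 4 Å MS, CH2Cl2, −40 → 0 °C
Reagents that add atoms: none
Why: Sc(OTf)3 binds the aldehyde oxygen of 9 and turns it into a 1-(metal-oxy)-2-silyloxyallyl cation spread over C8, C7 and C6, which the s-cis diene C9=C10–C1=C5 of 6 takes up in a highly asynchronous, probably stepwise (4+3) cycloaddition; the silyloxocarbenium ion left at C7 then passes TIPS to the C8 alkoxide, which frees the catalyst and unveils the C7 ketone, the course known for Lewis-acid (4+3) cycloadditions of 2-silyloxyacroleins with 1,3-dienes. Ring B closes when the second terminus of the three-carbon unit, by then an electron-rich enol-type carbon, collapses onto the far end of the allyl cation created by the first C–C bond (cation–olefin closure of a seven-membered ring), and the central diene bond remains as the tetrasubstituted C1=C10 alkene. C5 is set by approach of the reagent to the cyclopentene face opposite the 4α-OTBDPS group, so that C6 enters β and H5 ends α. C8 is set by the extended arrangement that the C10 methyl group, C2H2 and the OTIPS group on C7 impose, because this arrangement turns the outward-pointing O–Sc bond into the 8α silyl ether, which is also the equatorial and thermodynamically preferred configuration at this epimerisable position. The decisive selectivity is orientation: the oxygen-bearing terminus must join C9 and the CH2 terminus must join C5, and steric matching secures this, since the terminus with the Sc-bound oxygen meets the unsubstituted C9H2, whereas at C5 it would have to bond next to C4 and its TBDPS ether, where only the slim CH2 terminus fits. Preference for (4+3) over (4+2) addition rests on the bulky TIPS group, the mild catalyst and the low temperature.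

Step 7
Reactants: 10 cycloadduct ketone
Product: 12 4α-(tert-butyldiphenylsilyloxy)-8α-(triisopropylsilyloxy)-11,12,13,15-tetranorguaia-1(10),6-dien-7-yl triflate, via potassium enolate 11 (not isolated)
Conditions: KN(SiMe3)2, THF, −78 °C; then Comins' reagent, −78 → −30 °C
Reagents that add atoms: N-(5-chloropyridin-2-yl)bis(trifluoromethanesulfonimide), FC(F)(F)S(=O)(=O)N(c1ccc(Cl)cn1)S(=O)(=O)C(F)(F)F
Why: Kinetic enolisation and O-triflation: the base removes a C6 proton and not the C8 proton shielded by OTIPS, so the C6=C7 enol triflate forms and C8 is not disturbed.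

Step 8
Reactants: 12 enol triflate
Product: 13 methyl 4α-(tert-butyldiphenylsilyloxy)-8α-(triisopropylsilyloxy)-12,13,15-trinorguaia-1(10),6-dien-11-oate
Conditions: Pd(OAc)2 (5 mol %), dppp (6 mol %), CO (1 atm), MeOH, Et3N, DMF, 40 °C
Reagents that add atoms: carbon monoxide, [C-]#[O+]; methanol, CO
Why: Palladium-catalysed alkoxycarbonylation of an alkenyl triflate (oxidative addition to zerovalent palladium, CO insertion, methanolysis), which installs C11 on C7 and leaves the silyl ethers and the tetrasubstituted alkene untouched.

Step 9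
Reactants: 13 bis-silyl dienoate
Product: 14 methyl 4α,8α-dihydroxy-12,13,15-trinorguaia-1(10),6-dien-11-oate
Conditions: TBAF, AcOH (1:1), THF, rt
Reagents that add atoms: none
Why: Fluoride desilylation of both ethers in one operation, buffered with acetic acid so that the doubly allylic γ-proton at C5 of the unsaturated ester is not removed.

Step 10
Reactants: 14 dihydroxy dienoate
Product: 15 methyl 4α,8α-dihydroxy-12,13,15-trinorguai-1(10)-en-11-oate (H7 α, ester β)
Conditions: [Rh(nbd)(dppb)]BF4 (5 mol %), H2 (50 atm), CH2Cl2, rt
Reagents that add atoms: none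
Why: Hydroxyl-directed homogeneous hydrogenation: the allylic 8α-OH and the homoallylic 4α-OH both hold the cationic rhodium complex on the α-face, so hydrogen reaches C6 and C7 from α and makes the ester β and trans to O8, while the tetrasubstituted C1=C10 alkene is inert and high pressure suppresses allylic alcohol isomerisation.

Step 11
Reactants: 15 saturated dihydroxy ester
Product: 16 15-norguai-1(10)-ene-4α,8α,11-triol
Conditions: MeMgBr (6 equiv), THF, 0 °C → rt
Reagents that add atoms: methylmagnesium bromide, C[Mg]Br
Why: Double Grignard addition to the ester builds the C11 carbinol, and since O8 is present as a magnesium alkoxide that cannot leave, β-elimination is avoided and C7 keeps its configuration.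

Step 12
Reactants: 16 triol
Product: 17 8,11-O-benzylidene-15-norguai-1(10)-ene-4α,8α,11-triol (phenyl equatorial, acetal carbon S, 4α-OH free)
Conditions: PhCH(OMe)2, CSA (5 mol %), CH2Cl2, rt
Reagents that add atoms: benzaldehyde dimethyl acetal, COC(OC)c1ccccc1
Why: Acid-catalysed transacetalisation under thermodynamic control: only the 8,11-diol can form a six-membered cyclic acetal (phenyl equatorial), which frees 4-OH for oxidation, and an aldehyde acetal avoids the 1,3-diaxial methyl clash that a ketal would have with the C11 methyl groups.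

Step 13
Reactants: 17 acetal alcohol
Product: 18 8,11-O-benzylidene-8α,11-dihydroxy-15-norguai-1(10)-en-4-one
Conditions: Dess–Martin periodinane, pyridine, CH2Cl2, 0 °C
Reagents that add atoms: none
Why: Dess–Martin oxidation under buffered, non-enolising conditions, placed at the point where C6 is sp3 so that H5 is activated only by the new ketone and by C1=C10.

Step 14
Reactants: 18 ketone
Product: 19 8,11-O-benzylideneguaia-1(10),4(15)-diene-8α,11-diol
Conditions: Cp2TiMe2 (2.5 equiv), toluene, 65 °C, dark
Reagents that add atoms: dimethyltitanocene, [CH3-].[CH3-].[Ti+4].c1cc[cH-]c1.c1cc[cH-]c1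
Why: Petasis methylenation: the thermally formed titanium methylidene is non-basic and reacts through an oxatitanacyclobutane, so the β,γ-unsaturated ketone should be converted without enolisation, alkene migration or loss of C5.

Step 15
Reactants: 19 exocyclic alkene
Product: 20 8,11-O-benzylideneguai-1(10)-ene-8α,11-diol (4β-methyl, H4 α)
Conditions: RhCl(PPh3)3 (10 mol %), H2 (4 atm), benzene–EtOH, rt
Reagents that add atoms: none
Why: Homogeneous hydrogenation that accepts only the 1,1-disubstituted alkene; hydrogen is delivered to C4 from the α-face, opposite C6 on the neighbouring C5, which makes the methyl group β (cis to C6) and avoids the alkene migration typical of palladium on carbon.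

Step 16
Reactants: 20 acetal
Product: 21 (4S,5S,7S,8S)-guai-1(10)-ene-8α,11-diol
Conditions: CSA (10 mol %), MeOH, rt
Reagents that add atoms: none
Why: Acid-catalysed transacetalisation to methanol releases the diol under conditions too mild to ionise the tertiary carbinol or move the tetrasubstituted alkene.

Step 17
Reactants: 21 guai-1(10)-ene-8α,11-diol; 22 (E)-4-acetoxy-3-methoxycinnamic acid
Product: 23 8α-[(E)-4-acetoxy-3-methoxycinnamoyloxy]guai-1(10)-en-11-ol
Conditions: DCC, DMAP, CH2Cl2, 0 °C → rt
Reagents that add atoms: none
Why: Steglich esterification at the secondary 8-OH with retention at C8; the tertiary 11-OH is too hindered to compete and the acetate keeps the phenol from being acylated.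

Step 18
Reactants: 23 O-acetyl ester
Product: 24 8α-[(E)-feruloyloxy]guai-1(10)-en-11-ol (target, 4S,5S,7S,8S)
Conditions: pyrrolidine (3 equiv), CH2Cl2, 0 °C → rt
Reagents that add atoms: none
Why: Chemoselective aminolysis: the aryl acetate is far more electrophilic than the hindered secondary cinnamate, so only the phenol is released.

Compound list
1 | 3-ethoxycyclopent-2-en-1-one | CCOC1=CC(=O)CC1 | starting material
2 | isopropenylmagnesium bromide | C=C(C)[Mg]Br | starting material
3 | 3-ethoxy-1-(prop-1-en-2-yl)cyclopent-2-en-1-ol (racemic, not isolated) | CCOC1=CC(O)(C(C)=C)CC1 | intermediate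
4 | 3-(prop-1-en-2-yl)cyclopent-2-en-1-one | C=C(C)C1=CC(=O)CC1 | intermediate
5 | (R)-3-(prop-1-en-2-yl)cyclopent-2-en-1-ol | C=C(C)C1=C[C@H](O)CC1 | intermediate
6 | (R)-tert-butyldiphenylsilyl ether of 3-(prop-1-en-2-yl)cyclopent-2-en-1-ol | C=C(C)C1=C[C@H](O[Si](c2ccccc2)(c2ccccc2)C(C)(C)C)CC1 | intermediate
7 | 1,1-dimethoxypropan-2-one | COC(OC)C(C)=O | starting material
8 | 3,3-dimethoxy-2-(triisopropylsilyloxy)prop-1-ene | COC(OC)C(=C)O[Si](C(C)C)(C(C)C)C(C)C | intermediate
9 | 2-(triisopropylsilyloxy)prop-2-enal | O=CC(=C)O[Si](C(C)C)(C(C)C)C(C)C | intermediate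
10 | 4α-(tert-butyldiphenylsilyloxy)-8α-(triisopropylsilyloxy)-11,12,13,15-tetranorguai-1(10)-en-7-one | CC(C)[Si](C(C)C)(C(C)C)O[C@H]1CC(C)=C2CC[C@@H](O[Si](c3ccccc3)(c3ccccc3)C(C)(C)C)[C@@H]2CC1=O | intermediate
11 | potassium C6=C7 enolate of 10 (not isolated) | CC(C)[Si](C(C)C)(C(C)C)O[C@H]1CC(C)=C2CC[C@@H](O[Si](c3ccccc3)(c3ccccc3)C(C)(C)C)[C@@H]2C=C1[O-].[K+] | intermediate
12 | C6=C7 enol triflate of 10 | CC(C)[Si](C(C)C)(C(C)C)O[C@H]1CC(C)=C2CC[C@@H](O[Si](c3ccccc3)(c3ccccc3)C(C)(C)C)[C@@H]2C=C1OS(=O)(=O)C(F)(F)F | intermediate
13 | methyl 4α-(tert-butyldiphenylsilyloxy)-8α-(triisopropylsilyloxy)-12,13,15-trinorguaia-1(10),6-dien-11-oate | CC(C)[Si](C(C)C)(C(C)C)O[C@H]1CC(C)=C2CC[C@@H](O[Si](c3ccccc3)(c3ccccc3)C(C)(C)C)[C@@H]2C=C1C(=O)OC | intermediate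
14 | methyl 4α,8α-dihydroxy-12,13,15-trinorguaia-1(10),6-dien-11-oate | O[C@H]1CC(C)=C2CC[C@@H](O)[C@@H]2C=C1C(=O)OC | intermediate
15 | methyl 4α,8α-dihydroxy-12,13,15-trinorguai-1(10)-en-11-oate (H7 α) | O[C@H]1CC(C)=C2CC[C@@H](O)[C@@H]2C[C@@H]1C(=O)OC | intermediate
16 | 15-norguai-1(10)-ene-4α,8α,11-triol | O[C@H]1CC(C)=C2CC[C@@H](O)[C@@H]2C[C@@H]1C(C)(C)O | intermediate
17 | 8,11-O-benzylidene acetal of 16 (phenyl equatorial) | O1[C@H]2CC(C)=C3CC[C@@H](O)[C@@H]3C[C@@H]2C(C)(C)O[C@H]1c4ccccc4 | intermediate
18 | 8,11-O-benzylidene-8α,11-dihydroxy-15-norguai-1(10)-en-4-one | O1[C@H]2CC(C)=C3CCC(=O)[C@@H]3C[C@@H]2C(C)(C)O[C@H]1c4ccccc4 | intermediate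
19 | 8,11-O-benzylideneguaia-1(10),4(15)-diene-8α,11-diol | O1[C@H]2CC(C)=C3CCC(=C)[C@@H]3C[C@@H]2C(C)(C)O[C@H]1c4ccccc4 | intermediate
20 | 8,11-O-benzylideneguai-1(10)-ene-8α,11-diol (4β-methyl) | O1[C@H]2CC(C)=C3CC[C@H](C)[C@@H]3C[C@@H]2C(C)(C)O[C@H]1c4ccccc4 | intermediate
21 | (4S,5S,7S,8S)-guai-1(10)-ene-8α,11-diol | O[C@H]1CC(C)=C2CC[C@H](C)[C@@H]2C[C@@H]1C(C)(C)O | intermediate
22 | (E)-4-acetoxy-3-methoxycinnamic acid | COc1cc(/C=C/C(=O)O)ccc1OC(C)=O | starting material
23 | 8α-[(E)-4-acetoxy-3-methoxycinnamoyloxy]guai-1(10)-en-11-ol | COc1cc(/C=C/C(=O)O[C@H]2CC(C)=C3CC[C@H](C)[C@@H]3C[C@@H]2C(C)(C)O)ccc1OC(C)=O | intermediate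
24 | 8α-[(E)-feruloyloxy]guai-1(10)-en-11-ol | COc1cc(/C=C/C(=O)O[C@H]2CC(C)=C3CC[C@H](C)[C@@H]3C[C@@H]2C(C)(C)O)ccc1O | target

Total step count: 18. Longest linear sequence: 16 steps (steps 1–3 and 6–18).

Steps most likely to fail

Step 6. The main threat is addition of the three-carbon unit in the reversed orientation. The unhindered and more nucleophilic C9 terminus tends to bond to the CH2 (β) carbon of the activated acrolein, and this electronic bias works against the steric matching on which the step relies. Competing (4+2) addition and Lewis-acid ionisation of the dienyl silyl ether are lesser threats.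

Step 14. During the slow thermal methylenation, ketone 18 may enolise, with migration of C1=C10 into conjugation or loss of configuration at C5.

The fallback sets out from 18 and comes back at 19, and replaces the titanium carbene by a two-stage Peterson olefination:
- The non-basic organocerium reagent from Me3SiCH2Li and CeCl3 should add at −78 °C from the α-face to give the 4β-hydroxy-4α-(trimethylsilylmethyl) acetal F1.
- KH in THF then triggers syn elimination to 19, at a stage where no enolisable ketone is left.

Step 15. Facial selectivity of hydrogen delivery to the exocyclic alkene may be poor, or the alkene may migrate into ring A before reduction.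

The fallback sets out from 17 and comes back at 20, bypassing 18 and 19, and uses the 4α-carbinol itself as the stereochemical handle:
- MsCl and Et3N give the 4α-mesylate F2.
- Me2CuLi in Et2O at 0 °C should displace it with inversion to place the methyl group β.
- Anti elimination towards C5 is not available because H5 is cis to the leaving group.

Further compounds
F1 | step 14 | 8,11-O-benzylidene-4α-(trimethylsilylmethyl)-15-norguai-1(10)-ene-4β,8α,11-triol | O1[C@H]2CC(C)=C3CC[C@@](O)(C[Si](C)(C)C)[C@@H]3C[C@@H]2C(C)(C)O[C@H]1c4ccccc4
F2 | step 15 | 4α-methanesulfonate of 17 | O1[C@H]2CC(C)=C3CC[C@@H](OS(C)(=O)=O)[C@@H]3C[C@@H]2C(C)(C)O[C@H]1c4ccccc4
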